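Atom labels C1–C8 are those of the bicyclo[3.2.1]octane core of the target (C8 = ketone bridge) and are kept for the same atoms in every intermediate. Compound numbers are those of the steps and the compound list below.

## Analysis of the target

Target 24 is a bicyclo[3.2.1]oct-2-en-8-one. C1 (allyl) and C5 (methoxy) are the bridgeheads; the bridges are C2=C3(OMe)–C4(OAc), C6(3,4-dimethoxyphenyl)–C7(methyl) and the ketone carbon C8. It has five stereocentres, (1S,4S,5S,6S,7R). C1 and C5 are quaternary and tied together by the bicycle; the aryl group on C6 is exo (on the C8 side) and the methyl on C7 is endo, so the two are trans. The acetoxy group on C4 points to the C8 side of the enol ether bridge, away from the C6–C7 bridge. Sensitive features are the enol ether next to an allylic acetate (acid-labile and ionisable), the terminal alkene, the electron-rich arene, and, in any diketone precursor, a C5 between two carbonyl groups that nucleophilic base can cleave by retro-Claisen reaction. The difficulty lies in two quaternary bridgeheads, four contiguous stereocentres around the ring C8–C1–C7–C6–C5, and a C4 oxygen on the face that reduction of a 4-ketone cannot supply, because the endo hydrogen on C6 lies directly under C4. The strategy rests on that five-membered ring: C6 (benzylic) and C1 are 1,3-related through C7, so with C1 as a malonate carbon C6–C7–C1 is an aryl donor–acceptor cyclopropane and C5–C8 is the two-carbon unit of an α-methoxy acetate enol derivative.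

## Retrosynthetic reasoning

**C4–O bond (24 ⇒ 23).** The acetate is cut at C4–O with inversion, which leads to the epimeric allylic alcohol 23. This is chosen because hydride can reach C4 of dione 22 only from the C8 side and therefore puts the hydroxyl on the face of the C6–C7 bridge, the opposite of 24. The forward step must exchange the oxygen with inversion and bring in the acetyl group at once. C3 and C5 carry no hydrogen, so elimination cannot interfere.

**C4 carbonyl (23 ⇒ 22).** Going back to the 4,8-dione 22 removes the C4 stereocentre. The forward reduction must touch only C4; C8 is flanked by two quaternary carbons and is screened by C3 on one face and by the exo aryl group on the other.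

**C2=C3 (22 ⇒ 19, through 20 and 21).** The enone is opened at C2=C3 by a retro-aldol condensation to an aldehyde carbon C2 on C1 and a methoxyacetyl group (C4, C3) on C5. This cut is polarity-matched and unambiguous: the aldehyde, C8 and C5 cannot enolise, so only the C3 enol can add to C2. The ring closure is done under acid because C5 in 19–22 lies between two carbonyl groups. The aldehyde is carried as its dimethyl acetal in 19.

**C4–C5 (19 ⇒ 17, through enolate 18).** The methoxyacetyl group is removed from C5, leaving ketone 17, which can enolise only at C5. The forward C-acylation must occur anti to the C6 aryl group; that places C4 cis to C2, the only arrangement that can close the six-membered ring, and fixes the C5 methoxy group cis to aryl.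

**Oxidation-level changes (17 ⇒ 16 ⇒ 15 ⇒ 14).** Acetal 17 comes from keto aldehyde 16, which comes from diol 15 by double oxidation, and 15 from keto ester 14 by exhaustive reduction. No bond of the skeleton is cut; the detour turns the ester carbon into C2 at the aldehyde level and masks it for the enolate step.

**C1–allyl and C1–ester (14 ⇒ 13 ⇒ 12).** The allyl group is removed from C1 to give β-keto ester 13, and a second ester is added back to give 12. The forward allylation should occur anti to the C7 methyl. The second ester is needed only as the activating group of the cyclopropane.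

**C5–C6 and C1–C8 (12 ⇒ 7 + 10).** The cyclopentanone is cut into cis-cyclopropane 7 and ketene silyl acetal 10. The forward Lewis-acid (3+2) annulation forms both bonds and the ring, and inverts C6 so that the cis pair of 7 becomes the trans aryl/methyl pair. C7 is untouched and carries the absolute configuration.

**Cyclopropane and small pieces (7 ⇒ 4 + 6; 4 ⇒ 3 ⇒ 1 + 2; 6 ⇒ 5; 10 ⇒ 8).** Cyclopropane 7 is cut into Z-alkene 4 and diazomalonate 6; an asymmetric carbene transfer sets C6 and C7 together. Alkene 4 comes from alkyne 3 by syn semihydrogenation, and 3 from iodide 1 and propyne 2. Diazo compound 6 comes from malonate 5, and 10 from ester 8.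

## Alternatives that were turned down

**Alternative 1:** The C6–aryl and C4–C5 bonds are cut together, leaving the trans enone A2, 2-methoxyacrolein A3 and an aryl copper nucleophile. In the forward key step the aryl group adds to C6 of A2 anti to the C7 methyl, and the resulting α-methoxy enolate adds through C5 to the aldehyde of A3 to give A1. In its favour, three components are joined in one flask, the trans aryl/methyl relation follows from anti addition, and C4 arrives as an alcohol. On the C4 oxidation level this alternative is stronger than the chosen route, which needs a reduction and an inversion. Against it, the key step closes no ring. The C1–C2 bond to a quaternary bridgehead must still be made by joining an enolate carbon to the terminal carbon of an enol ether, which is not a polarity-matched closure. The C4 configuration is set in a reversible intermolecular aldol of a fully substituted enolate, and A2 with two stereocentres must first be made as a single enantiomer. The chosen strategy offers in its place a ring closure and the C6 stereocentre in the same step, and two later ring-forming steps that are both polarity-matched.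

**Alternative 2:** The C1–C7 bond is cut and the C7 methyl is traced back to a vinyl group on C6. In the forward key step a tertiary α-keto radical at C1, released from selenide A5 by a tin hydride, adds 5-exo-trig to the vinyl group; hydrogen transfer then leaves the methyl and gives A4. In its favour, the C5–C6 bond can be set early by a sigmatropic step, and radical conditions tolerate congestion and the ketones. Against it, the methyl orientation at C7 depends only on the conformation of the vinyl group in the cyclisation, and A5 needs a diastereoselective double functionalisation of one of two carbonyl α-positions. A4 still lacks the C3 methoxy group and the C2=C3 double bond, so several oxidation steps follow in the presence of two ketones. No step gives an obvious entry to one enantiomer. It is weaker than the chosen strategy in stereocontrol and no shorter.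

**Alternative 3:** The C5–C6 bond is cut heterolytically, with C6 as a benzylic cation and C5 as the central carbon of an enolised 2-methoxy-1,3-diketone; both are held in dihydrobenzofuranone A7, which comes from allyl ether A8 by a dearomative para-Claisen rearrangement. In the forward key step acid ionises the benzylic C–O bond of A7 and the enol closes on the cation through C5 to give A6. In its favour, it is the shortest route and follows the likely biogenesis, and A6 is the same compound as 22, so the last two steps would be shared. On step economy it is clearly stronger than the chosen route. Against it, the cation erases C6, so the result depends on the partition between return to oxygen and attack through carbon and between the two C6 epimers. The absolute configuration would have to come from A8 and from a dearomative Claisen step for which no enantioselective control is evident, and the acid meets an enol ether and an allyl group. The chosen strategy offers in its place an absolute configuration set in one catalytic step and relayed by stereospecific bond formation, with C6 fixed by inversion and not by equilibration, at the cost of roughly twice the number of steps.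

Key step: step 6

Assumption: Rh2(S-NTTL)4 is taken to deliver the (2R,3R) enantiomer of 7; if the sense of induction on this cis-alkene is the opposite, the mirror-image catalyst Rh2(R-NTTL)4 is used and nothing else changes.

Remark: the double-bond geometry of 10 is drawn as the Z isomer expected from the chelated enolate; it is destroyed in step 6 and either isomer serves.

## Steps

Step 1
Reactants: 1 4-iodo-1,2-dimethoxybenzene; 2 propyne
Product: 3 1,2-dimethoxy-4-(prop-1-yn-1-yl)benzene
Conditions: PdCl2(PPh3)2 (2 mol%), CuI (4 mol%), Et3N, THF, rt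
Reagents that add atoms: none
Why: Sonogashira coupling of an aryl iodide with a terminal alkyne is reliable at room temperature, and an electron-rich iodide is a normal substrate.

Step 2
Reactants: 3 1,2-dimethoxy-4-(prop-1-yn-1-yl)benzene
Product: 4 (Z)-1,2-dimethoxy-4-(prop-1-en-1-yl)benzene
Conditions: H2 (1 atm), Pd/CaCO3 poisoned with Pb(OAc)2, quinoline, EtOAc, rt
Reagents that add atoms: none
Why: Lindlar semihydrogenation adds hydrogen syn on the poisoned surface and should give the Z alkene in higher geometric purity than a Wittig ethylidenation; the geometry becomes the cis relation of the cyclopropane.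

Step 3
Reactants: 5 dimethyl malonate
Product: 6 dimethyl 2-diazopropanedioate
Conditions: 4-acetamidobenzenesulfonyl azide, Et3N, MeCN, 0 °C → rt
Reagents that add atoms: 4-acetamidobenzenesulfonyl azide, CC(=O)Nc1ccc(cc1)S(=O)(=O)N=[N+]=[N-]
Why: Regitz diazo transfer to an active methylene compound is a standard preparation of diazomalonates.

Step 4
Reactants: 4 (Z)-1,2-dimethoxy-4-(prop-1-en-1-yl)benzene; 6 dimethyl 2-diazopropanedioate
Product: 7 dimethyl (2R,3R)-2-(3,4-dimethoxyphenyl)-3-methylcyclopropane-1,1-dicarboxylate (aryl and methyl cis)
Conditions: Rh2(S-NTTL)4 (1 mol%), CH2Cl2, 40 °C, slow addition of 6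
Reagents that add atoms: none
Why: Dirhodium-carboxylate-catalysed cyclopropanation of a styrene with a malonate carbenoid is concerted, so the Z geometry of 4 should be kept as the cis aryl/methyl relation; the chiral tert-leucinate pocket of the catalyst selects the alkene face and thereby sets C6 and C7 together.

Step 5
Reactants: 8 methyl 2-methoxyacetate
Product: 10 (Z)-tert-butyl[(1,2-dimethoxyethenyl)oxy]dimethylsilane, via chelated lithium ester enolate 9 (not isolated)
Conditions: LDA, THF, −78 °C; then TBSCl, DMPU, −78 °C → rt
Reagents that add atoms: tert-butyldimethylsilyl chloride, CC(C)(C)[Si](C)(C)Cl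
Why: Deprotonation of the α-alkoxy ester gives the chelated enolate 9, and O-silylation in the presence of DMPU traps it as the ketene silyl acetal 10; the bulky silyl group is chosen for step 6.

Step 6
Reactants: 7 dimethyl (2R,3R)-2-(3,4-dimethoxyphenyl)-3-methylcyclopropane-1,1-dicarboxylate; 10 (Z)-tert-butyl[(1,2-dimethoxyethenyl)oxy]dimethylsilane
Product: 12 dimethyl (3S,4S,5R)-4-(3,4-dimethoxyphenyl)-3-methoxy-5-methyl-2-oxocyclopentane-1,1-dicarboxylate, via cyclic silyl methyl ketal 11 (not isolated)
Conditions: Sc(OTf)3 (10 mol%), 10 (2 equiv), 4 Å molecular sieves, CH2Cl2, −20 → 0 °C; then 1 M HCl, THF, rt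
Reagents that add atoms: none
Why: Sc(OTf)3 chelates the two ester carbonyls of 7 and polarises the C1–C6 bond, whose positive end is stabilised by the dimethoxyphenyl group; 10 attacks C6 through its methoxy-bearing carbon from the side opposite to the departing malonate carbon and forms C5–C6 with inversion. The scandium malonate then adds to the silyloxy(methoxy)carbenium carbon C8 in a 5-exo-trig closure that forms C1–C8 and the five-membered ring as mixed ketal 11, which aqueous acid collapses to ketone 12. The closest known reactions are the Lewis-acid (3+2) annulations of 2-arylcyclopropane-1,1-diesters with enol silyl ethers and with ketenes. C6 is controlled by the configuration of the cyclopropane: inversion turns the cis aryl/methyl pair of 7 into the trans pair of 12, while C7 is not touched and carries the absolute configuration. C5 settles by enolisation with methoxy trans to aryl and is of no consequence, since it is re-made from an enolate in step 12. The step needs stereospecific opening and not ionisation, which low temperature, a chlorinated solvent of low polarity and the high nucleophilicity of 10 should favour. It also needs ring closure and not silyl transfer to the malonate, which the bulky tert-butyldimethylsilyl group retards.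

Step 7
Reactants: 12 dimethyl (3S,4S,5R)-4-(3,4-dimethoxyphenyl)-3-methoxy-5-methyl-2-oxocyclopentane-1,1-dicarboxylate
Product: 13 methyl (3S,4S,5R)-4-(3,4-dimethoxyphenyl)-3-methoxy-5-methyl-2-oxocyclopentane-1-carboxylate (C1 epimers and enol in equilibrium)
Conditions: LiCl, H2O (2 equiv), DMSO, 120 °C
Reagents that add atoms: none
Why: Krapcho demethoxycarbonylation: chloride attacks an ester methyl group and the carboxylate loses CO2 readily because the carbanion left behind is a β-keto ester enolate; that enolate resists a second attack at this temperature, so the reaction should stop after one ester.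

Step 8
Reactants: 13 methyl (3S,4S,5R)-4-(3,4-dimethoxyphenyl)-3-methoxy-5-methyl-2-oxocyclopentane-1-carboxylate
Product: 14 methyl (1R,3S,4S,5R)-4-(3,4-dimethoxyphenyl)-3-methoxy-5-methyl-2-oxo-1-(prop-2-en-1-yl)cyclopentane-1-carboxylate
Conditions: K2CO3, allyl bromide, acetone, 50 °C
Reagents that add atoms: allyl bromide, C=CCBr
Why: C-alkylation of a cyclic β-keto ester enolate; the allyl group should enter planar C1 on the face opposite to the adjacent C7 methyl (1,2-induction), which places allyl trans to methyl and the ester carbon, the later C2, cis to it.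

Step 9
Reactants: 14 methyl (1R,3S,4S,5R)-4-(3,4-dimethoxyphenyl)-3-methoxy-5-methyl-2-oxo-1-(prop-2-en-1-yl)cyclopentane-1-carboxylate
Product: 15 (2S,3R,4S,5S)-4-(3,4-dimethoxyphenyl)-2-(hydroxymethyl)-5-methoxy-3-methyl-2-(prop-2-en-1-yl)cyclopentan-1-ol (both C1 carbinol epimers)
Conditions: LiAlH4, THF, 0 °C
Reagents that add atoms: none
Why: Hydride reduction of ester and ketone together; the over-reduction is accepted because alkene and aryl ethers are inert and both carbinols are re-oxidised in step 10, which is simpler than a partial reduction of a hindered ester beside a ketone.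

Step 10
Reactants: 15 (2S,3R,4S,5S)-4-(3,4-dimethoxyphenyl)-2-(hydroxymethyl)-5-methoxy-3-methyl-2-(prop-2-en-1-yl)cyclopentan-1-ol
Product: 16 (1S,3S,4S,5R)-4-(3,4-dimethoxyphenyl)-3-methoxy-5-methyl-2-oxo-1-(prop-2-en-1-yl)cyclopentane-1-carbaldehyde
Conditions: Dess–Martin periodinane (2.5 equiv), CH2Cl2, 0 °C → rt
Reagents that add atoms: none
Why: Dess–Martin oxidation converts the primary and the secondary alcohol under neutral, non-nucleophilic conditions, which matters because the product is a 2-formyl ketone with a quaternary α-carbon that nucleophilic base would deformylate.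

Step 11
Reactants: 16 (1S,3S,4S,5R)-4-(3,4-dimethoxyphenyl)-3-methoxy-5-methyl-2-oxo-1-(prop-2-en-1-yl)cyclopentane-1-carbaldehyde
Product: 17 (2S,3R,4S,5S)-2-(dimethoxymethyl)-4-(3,4-dimethoxyphenyl)-5-methoxy-3-methyl-2-(prop-2-en-1-yl)cyclopentan-1-one
Conditions: HC(OMe)3, MeOH, CeCl3·7H2O (cat.), rt
Reagents that add atoms: trimethyl orthoformate, COC(OC)OC; methanol, CO
Why: Lanthanide-catalysed acetalisation with an orthoformate is selective for aldehydes over ketones, and the C8 ketone is in addition flanked by a quaternary and a tertiary carbon; the acetal masks the one group that would not survive the amide base of step 12.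

Step 12
Reactants: 17 (2S,3R,4S,5S)-2-(dimethoxymethyl)-4-(3,4-dimethoxyphenyl)-5-methoxy-3-methyl-2-(prop-2-en-1-yl)cyclopentan-1-one
Product: 19 (2S,3R,4S,5R)-2-(dimethoxymethyl)-4-(3,4-dimethoxyphenyl)-5-methoxy-5-(2-methoxyacetyl)-3-methyl-2-(prop-2-en-1-yl)cyclopentan-1-one, via lithium cyclopentenolate 18 (not isolated)
Conditions: LiHMDS, THF, −78 °C; then addition to MeOCH2COCl (1.5 equiv), THF, −78 → −40 °C
Reagents that add atoms: methoxyacetyl chloride, COCC(Cl)=O
Why: Enolisation is possible only at C5 and gives enolate 18; Claisen-type C-acylation of the preformed lithium enolate by the acid chloride is irreversible and should occur on the face opposite to the C6 aryl group, which puts the new C4 carbon cis to the C2 acetal and leaves the C5 methoxy group cis to aryl as in the target.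

Step 13
Reactants: 19 (2S,3R,4S,5R)-2-(dimethoxymethyl)-4-(3,4-dimethoxyphenyl)-5-methoxy-5-(2-methoxyacetyl)-3-methyl-2-(prop-2-en-1-yl)cyclopentan-1-one
Product: 22 (1S,5R,6S,7R)-6-(3,4-dimethoxyphenyl)-3,5-dimethoxy-7-methyl-1-(prop-2-en-1-yl)bicyclo[3.2.1]oct-2-ene-4,8-dione, via keto aldehyde 20 (not isolated), via aldol adduct 21 (not isolated)
Conditions: p-TsOH·H2O (0.2 equiv), acetone/H2O, rt; then toluene, 80 °C
Reagents that add atoms: none
Why: Aqueous acid unmasks aldehyde 20; the methoxyacetyl ketone can enolise only towards C3 and the aldehyde not at all, so an acid-catalysed intramolecular aldol addition forms C2–C3 and the six-membered ring (6-enolendo-exo-trig) as 21, which dehydrates to the α-methoxy enone 22. Acid is used instead of alkoxide because C5 lies between two carbonyl groups and would suffer retro-Claisen cleavage.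

Step 14
Reactants: 22 (1S,5R,6S,7R)-6-(3,4-dimethoxyphenyl)-3,5-dimethoxy-7-methyl-1-(prop-2-en-1-yl)bicyclo[3.2.1]oct-2-ene-4,8-dione
Product: 23 (1S,4R,5S,6S,7R)-6-(3,4-dimethoxyphenyl)-4-hydroxy-3,5-dimethoxy-7-methyl-1-(prop-2-en-1-yl)bicyclo[3.2.1]oct-2-en-8-one (hydroxyl on the face of the C6–C7 bridge)
Conditions: NaBH4, CeCl3·7H2O, MeOH, −78 °C; NaHCO3 work-up
Reagents that add atoms: none
Why: Luche reduction adds hydride 1,2 to the enone carbonyl C4; C8 is flanked by two quaternary carbons and screened by C3 on one face and the exo aryl group on the other. The endo hydrogen on C6 lies under C4, so hydride should enter from the C8 side and place the hydroxyl on the face of the C6–C7 bridge (4R).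

Step 15
Reactants: 23 (1S,4R,5S,6S,7R)-6-(3,4-dimethoxyphenyl)-4-hydroxy-3,5-dimethoxy-7-methyl-1-(prop-2-en-1-yl)bicyclo[3.2.1]oct-2-en-8-one
Product: 24 (1S,4S,5S,6S,7R)-6-(3,4-dimethoxyphenyl)-3,5-dimethoxy-7-methyl-8-oxo-1-(prop-2-en-1-yl)bicyclo[3.2.1]oct-2-en-4-yl acetate
Conditions: PPh3, DIAD, AcOH, THF, 0 °C → rt
Reagents that add atoms: acetic acid, CC(=O)O
Why: Mitsunobu esterification activates the hydroxyl as an alkoxyphosphonium ion and acetate displaces it with inversion from the open C8 side, which sets 4S and installs the acetyl group in one operation; C3 and C5 carry no hydrogen, so elimination cannot compete, and the neutral conditions spare the enol ether.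

## Compound list

1 | 4-iodo-1,2-dimethoxybenzene | COc1ccc(I)cc1OC | starting material
2 | propyne | CC#C | starting material
3 | 1,2-dimethoxy-4-(prop-1-yn-1-yl)benzene | CC#Cc1ccc(OC)c(OC)c1 | intermediate
4 | (Z)-1,2-dimethoxy-4-(prop-1-en-1-yl)benzene | C/C=C\c1ccc(OC)c(OC)c1 | intermediate
5 | dimethyl malonate | COC(=O)CC(=O)OC | starting material
6 | dimethyl 2-diazopropanedioate | COC(=O)C(=[N+]=[N-])C(=O)OC | intermediate
7 | dimethyl (2R,3R)-2-(3,4-dimethoxyphenyl)-3-methylcyclopropane-1,1-dicarboxylate | COC(=O)C1(C(=O)OC)[C@H](C)[C@@H]1c1ccc(OC)c(OC)c1 | intermediate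
8 | methyl 2-methoxyacetate | COCC(=O)OC | starting material
9 | chelated lithium enolate of methyl 2-methoxyacetate (enolate oxygen cis to the vinylic methoxy group) | CO/C=C(\[O-])OC.[Li+] | intermediate (not isolated)
10 | (Z)-tert-butyl[(1,2-dimethoxyethenyl)oxy]dimethylsilane | CO/C=C(\O[Si](C)(C)C(C)(C)C)OC | intermediate
11 | dimethyl (4S,5R)-2-[(tert-butyldimethylsilyl)oxy]-4-(3,4-dimethoxyphenyl)-2,3-dimethoxy-5-methylcyclopentane-1,1-dicarboxylate (C2 and C3 not defined) | COC(=O)C1(C(=O)OC)[C@H](C)[C@@H](c2ccc(OC)c(OC)c2)C(OC)C1(OC)O[Si](C)(C)C(C)(C)C | intermediate (not isolated)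
12 | dimethyl (3S,4S,5R)-4-(3,4-dimethoxyphenyl)-3-methoxy-5-methyl-2-oxocyclopentane-1,1-dicarboxylate | COC(=O)C1(C(=O)OC)[C@H](C)[C@@H](c2ccc(OC)c(OC)c2)[C@H](OC)C1=O | intermediate
13 | methyl (3S,4S,5R)-4-(3,4-dimethoxyphenyl)-3-methoxy-5-methyl-2-oxocyclopentane-1-carboxylate (C1 labile) | COC(=O)C1[C@H](C)[C@@H](c2ccc(OC)c(OC)c2)[C@H](OC)C1=O | intermediate
14 | methyl (1R,3S,4S,5R)-4-(3,4-dimethoxyphenyl)-3-methoxy-5-methyl-2-oxo-1-(prop-2-en-1-yl)cyclopentane-1-carboxylate | C=CC[C@@]1(C(=O)OC)[C@H](C)[C@@H](c2ccc(OC)c(OC)c2)[C@H](OC)C1=O | intermediate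
15 | (2S,3R,4S,5S)-4-(3,4-dimethoxyphenyl)-2-(hydroxymethyl)-5-methoxy-3-methyl-2-(prop-2-en-1-yl)cyclopentan-1-ol (both C1 epimers) | C=CC[C@@]1(CO)[C@H](C)[C@@H](c2ccc(OC)c(OC)c2)[C@H](OC)C1O | intermediate
16 | (1S,3S,4S,5R)-4-(3,4-dimethoxyphenyl)-3-methoxy-5-methyl-2-oxo-1-(prop-2-en-1-yl)cyclopentane-1-carbaldehyde | C=CC[C@@]1(C=O)[C@H](C)[C@@H](c2ccc(OC)c(OC)c2)[C@H](OC)C1=O | intermediate
17 | (2S,3R,4S,5S)-2-(dimethoxymethyl)-4-(3,4-dimethoxyphenyl)-5-methoxy-3-methyl-2-(prop-2-en-1-yl)cyclopentan-1-one | C=CC[C@@]1(C(OC)OC)[C@H](C)[C@@H](c2ccc(OC)c(OC)c2)[C@H](OC)C1=O | intermediate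
18 | lithium 5-(dimethoxymethyl)-3-(3,4-dimethoxyphenyl)-2-methoxy-4-methyl-5-(prop-2-en-1-yl)cyclopent-1-en-1-olate, configured as 17 | C=CC[C@@]1(C(OC)OC)[C@H](C)[C@@H](c2ccc(OC)c(OC)c2)C(OC)=C1[O-].[Li+] | intermediate (not isolated)
19 | (2S,3R,4S,5R)-2-(dimethoxymethyl)-4-(3,4-dimethoxyphenyl)-5-methoxy-5-(2-methoxyacetyl)-3-methyl-2-(prop-2-en-1-yl)cyclopentan-1-one | C=CC[C@@]1(C(OC)OC)[C@H](C)[C@@H](c2ccc(OC)c(OC)c2)[C@](OC)(C(=O)COC)C1=O | intermediate
20 | (1S,3R,4S,5R)-4-(3,4-dimethoxyphenyl)-3-methoxy-3-(2-methoxyacetyl)-5-methyl-2-oxo-1-(prop-2-en-1-yl)cyclopentane-1-carbaldehyde | C=CC[C@@]1(C=O)[C@H](C)[C@@H](c2ccc(OC)c(OC)c2)[C@](OC)(C(=O)COC)C1=O | intermediate (not isolated)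
21 | (1S,5R,6S,7R)-6-(3,4-dimethoxyphenyl)-2-hydroxy-3,5-dimethoxy-7-methyl-1-(prop-2-en-1-yl)bicyclo[3.2.1]octane-4,8-dione (C2 and C3 not defined) | C=CC[C@]12C(O)C(OC)C(=O)[C@](OC)(C1=O)[C@H](c1ccc(OC)c(OC)c1)[C@H]2C | intermediate (not isolated)
22 | (1S,5R,6S,7R)-6-(3,4-dimethoxyphenyl)-3,5-dimethoxy-7-methyl-1-(prop-2-en-1-yl)bicyclo[3.2.1]oct-2-ene-4,8-dione | C=CC[C@]12C=C(OC)C(=O)[C@](OC)(C1=O)[C@H](c1ccc(OC)c(OC)c1)[C@H]2C | intermediate
23 | (1S,4R,5S,6S,7R)-6-(3,4-dimethoxyphenyl)-4-hydroxy-3,5-dimethoxy-7-methyl-1-(prop-2-en-1-yl)bicyclo[3.2.1]oct-2-en-8-one | C=CC[C@]12C=C(OC)[C@@H](O)[C@](OC)(C1=O)[C@H](c1ccc(OC)c(OC)c1)[C@H]2C | intermediate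
24 | (1S,4S,5S,6S,7R)-6-(3,4-dimethoxyphenyl)-3,5-dimethoxy-7-methyl-8-oxo-1-(prop-2-en-1-yl)bicyclo[3.2.1]oct-2-en-4-yl acetate | C=CC[C@]12C=C(OC)[C@H](OC(C)=O)[C@](OC)(C1=O)[C@H](c1ccc(OC)c(OC)c1)[C@H]2C | target

## Step count and least certain steps

Total: 15 steps. Longest linear sequence: 13 steps (steps 1, 2, 4 and 6 to 15).

**Step 6 (key step).** The most likely failure is that the ring does not close. Silyl transfer from the silyloxycarbenium ion to the scandium malonate can outrun C1–C8 bond formation, because an ester-derived oxocarbenium ion is a weaker electrophile than the ketone-derived ones of the established enol silyl ether annulations. A second concern is partial ionisation at C6 caused by the very electron-rich aryl group; this would erode the aryl/methyl relation but not the enantiomeric purity, which C7 carries. The fallback accepts ring opening and closes the ring by a different reaction. It sets out from 7 and 8. Ester 8 is converted with LDA and TMSCl into (Z)-[(1,2-dimethoxyethenyl)oxy]trimethylsilane F1, whose small silyl group favours transfer. Sc(OTf)3-catalysed homo-Michael opening of 7 by F1 at C6, with inversion, should give after aqueous work-up trimethyl (2R,3S)-3-(3,4-dimethoxyphenyl)-4-methoxy-2-methylbutane-1,1,4-tricarboxylate F2. Krapcho demethoxycarbonylation of its malonate end (LiCl, wet DMSO, 150 °C) would give dimethyl (3S,4S)-3-(3,4-dimethoxyphenyl)-2-methoxy-4-methylhexanedioate F3. Dieckmann condensation (KOtBu, THF) should then close C1–C8; only this regiochemistry yields an enolisable β-keto ester, so it is the one driven to completion. The fallback comes back to the route at 13.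

**Step 4.** The most likely failure is insufficient enantioselectivity, possibly with some loss of the cis geometry. A malonate carbenoid carries two identical esters, so face selection rests only on how the cis-disubstituted, electron-rich alkene approaches the catalyst, and a very electron-rich styrene can make the carbene addition less synchronous. The fallback changes the carbene source and the metal. It sets out from 4 and 5. Malonate 5 is converted with PhI(OAc)2 and KOH in MeCN into dimethyl 2-(phenyl-λ3-iodanylidene)propanedioate F4. This ylide transfers the malonate carbene to 4 under Cu(MeCN)4PF6 with a side-arm-modified chiral bis(oxazoline) ligand at −40 °C, a catalyst class used for cis-1,2-disubstituted alkenes. The fallback comes back to the route at 7.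

**Step 8.** The most likely failure is poor facial selectivity at C1, because the aryl group on C6 shields the face opposite to the C7 methyl from a 1,3-position and the two effects oppose each other. The fallback replaces substrate control by catalyst control. It sets out from 13, which is allylated with allyl acetate under Pd2(dba)3 and one enantiomer of N,N'-bis(2-diphenylphosphinobenzoyl)-1,2-diaminocyclohexane (palladium-catalysed asymmetric allylic alkylation of a β-keto ester), the ligand enantiomer being chosen to reinforce attack anti to methyl. It comes back to the route at 14 and makes no new compound (F0).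

**Step 12.** The most likely failure is O-acylation of the fully substituted enolate, or C-acylation on the aryl face, because C5 is flanked by the aryl-bearing C6 and becomes quaternary. The fallback delivers the acyl group intramolecularly from the C2 oxygen, which enforces both C-acylation and the cis relation of C4 and C2. It sets out from diol 15. Selective esterification of the primary hydroxyl with methoxyacetyl chloride and pyridine at −40 °C would give [4-(3,4-dimethoxyphenyl)-2-hydroxy-3-methoxy-5-methyl-1-(prop-2-en-1-yl)cyclopentyl]methyl 2-methoxyacetate F5. Dess–Martin oxidation would give [4-(3,4-dimethoxyphenyl)-3-methoxy-5-methyl-2-oxo-1-(prop-2-en-1-yl)cyclopentyl]methyl 2-methoxyacetate F6. LiHMDS should then form the C5 enolate, which attacks the tethered ester through a six-membered transition state. The tetrahedral intermediate is a stable cyclic hemiketal alkoxide, and work-up gives 4-(3,4-dimethoxyphenyl)-2-(hydroxymethyl)-5-methoxy-5-(2-methoxyacetyl)-3-methyl-2-(prop-2-en-1-yl)cyclopentan-1-one F7 in equilibrium with that hemiketal. Dess–Martin oxidation of the open form leads to keto aldehyde 20, where the fallback comes back to the route; the acid treatment of step 13 then gives 22.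

**Step 15.** The most likely failure is slow displacement at a carbon next to the quaternary C5. This would leave room for SN2' attack of acetate at C2 or for acyl transfer with retention. The fallback uses thermodynamic control instead of substitution. It sets out from 23, which is a β-hydroxy ketone (C4 carbinol, C5, C8 ketone). Catalytic DBU in toluene should open C4–C5 by retro-aldol reaction to a C5 enolate and a 2-methoxy enal that stays tethered through C1, so re-closure can only regenerate the same C5 configuration. The epimer with the hydroxyl on the C8 side avoids the contact with the endo hydrogen on C6 and should be favoured at equilibrium: (1S,4S,5S,6S,7R)-6-(3,4-dimethoxyphenyl)-4-hydroxy-3,5-dimethoxy-7-methyl-1-(prop-2-en-1-yl)bicyclo[3.2.1]oct-2-en-8-one F8. Acetylation with Ac2O, DMAP and pyridine brings the fallback back to the route at 24.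

## Further compounds

F1 | step 6 | (Z)-[(1,2-dimethoxyethenyl)oxy]trimethylsilane | CO/C=C(\O[Si](C)(C)C)OC
F2 | step 6 | trimethyl (2R,3S)-3-(3,4-dimethoxyphenyl)-4-methoxy-2-methylbutane-1,1,4-tricarboxylate (C4 epimers) | COC(=O)C(C(=O)OC)[C@H](C)[C@@H](c1ccc(OC)c(OC)c1)C(OC)C(=O)OC
F3 | step 6 | dimethyl (3S,4S)-3-(3,4-dimethoxyphenyl)-2-methoxy-4-methylhexanedioate (C2 epimers) | COC(=O)C[C@H](C)[C@@H](c1ccc(OC)c(OC)c1)C(OC)C(=O)OC
F4 | step 4 | dimethyl 2-(phenyl-λ3-iodanylidene)propanedioate | COC(=O)[C-](C(=O)OC)[I+]c1ccccc1
F0 | step 8 | none | none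
F5 | step 12 | [4-(3,4-dimethoxyphenyl)-2-hydroxy-3-methoxy-5-methyl-1-(prop-2-en-1-yl)cyclopentyl]methyl 2-methoxyacetate, configured as 15 | C=CC[C@@]1(COC(=O)COC)[C@H](C)[C@@H](c2ccc(OC)c(OC)c2)[C@H](OC)C1O
F6 | step 12 | [4-(3,4-dimethoxyphenyl)-3-methoxy-5-methyl-2-oxo-1-(prop-2-en-1-yl)cyclopentyl]methyl 2-methoxyacetate, configured as 14 | C=CC[C@@]1(COC(=O)COC)[C@H](C)[C@@H](c2ccc(OC)c(OC)c2)[C@H](OC)C1=O
F7 | step 12 | 4-(3,4-dimethoxyphenyl)-2-(hydroxymethyl)-5-methoxy-5-(2-methoxyacetyl)-3-methyl-2-(prop-2-en-1-yl)cyclopentan-1-one, configured as 19, in equilibrium with its cyclic hemiketal | C=CC[C@@]1(CO)[C@H](C)[C@@H](c2ccc(OC)c(OC)c2)[C@](OC)(C(=O)COC)C1=O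
F8 | step 15 | (1S,4S,5S,6S,7R)-6-(3,4-dimethoxyphenyl)-4-hydroxy-3,5-dimethoxy-7-methyl-1-(prop-2-en-1-yl)bicyclo[3.2.1]oct-2-en-8-one | C=CC[C@]12C=C(OC)[C@H](O)[C@](OC)(C1=O)[C@H](c1ccc(OC)c(OC)c1)[C@H]2C
A1 | alternative 1 | 2-allyl-4-(3,4-dimethoxyphenyl)-5-(1-hydroxy-2-methoxyprop-2-enyl)-5-methoxy-3-methylcyclopentan-1-one | C=CC[C@H]1[C@H](C)[C@@H](c2ccc(OC)c(OC)c2)[C@](OC)([C@@H](O)C(OC)=C)C1=O
A2 | alternative 1 | trans-2-methoxy-4-methyl-5-(prop-2-en-1-yl)cyclopent-2-en-1-one | C=CC[C@H]1[C@H](C)C=C(OC)C1=O
A3 | alternative 1 | 2-methoxyprop-2-enal | C=C(OC)C=O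
A4 | alternative 2 | 1-allyl-6-(3,4-dimethoxyphenyl)-5-methoxy-7-methylbicyclo[3.2.1]octane-4,8-dione | C=CC[C@]12CCC(=O)[C@](OC)(C1=O)[C@H](c1ccc(OC)c(OC)c1)[C@H]2C
A5 | alternative 2 | 2-[1-(3,4-dimethoxyphenyl)prop-2-en-1-yl]-2-methoxy-4-(phenylselanyl)-4-(prop-2-en-1-yl)cyclohexane-1,3-dione (C4 not defined) | C=CCC1([Se]c2ccccc2)CCC(=O)[C@](OC)(C1=O)[C@@H](C=C)c1ccc(OC)c(OC)c1
A6 | alternative 3 | 1-allyl-6-(3,4-dimethoxyphenyl)-3,5-dimethoxy-7-methylbicyclo[3.2.1]oct-2-ene-4,8-dione (identical with 22) | C=CC[C@]12C=C(OC)C(=O)[C@](OC)(C1=O)[C@H](c1ccc(OC)c(OC)c1)[C@H]2C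
A7 | alternative 3 | 2-(3,4-dimethoxyphenyl)-5,7-dimethoxy-3-methyl-3a-(prop-2-en-1-yl)-3,3a-dihydro-1-benzofuran-6(2H)-one | C=CC[C@]12C=C(OC)C(=O)C(OC)=C1O[C@H](c1ccc(OC)c(OC)c1)[C@H]2C
A8 | alternative 3 | trans-2-(3,4-dimethoxyphenyl)-5,7-dimethoxy-3-methyl-6-(prop-2-en-1-yloxy)-2,3-dihydro-1-benzofuran | C=CCOc1c(OC)cc2c(c1OC)O[C@H](c1ccc(OC)c(OC)c1)[C@H]2C
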